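1. Retrosynthesis: the C15 ketone goes back to an allylic CH2 (SeO2, then MnO2); rings C and D are then cut together at C12–C13 (retro-ene) and C11–C15 (retro-Claisen), which gives a 2-isopropenyl-2,3-dihydrooxepine fused to ring B at C8=C9.
2. The oxepine (C11=C12) and ring B (C8=C9) are cut by metathesis and C6–C7 by allylation, leaving ring-A aldehyde 7 (from 2-methylcyclohexane-1,3-dione) and allylic chloride 12 (from methacrolein).
3. Forward: ring A (steps 1–6), side chain (7–8), union and oxidation (9–10), ring B then the oxepine in one metathesis cascade (11), C6/C1 adjustment (12–14), rings C and D in one thermal operation (15), C15 oxidation (16–17).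
4. Enabling feature: in ring D the C12 carbinol is homoallylic to the exocyclic C16=C17 (carbonyl-ene retron); the aldehyde this unveils at C12 has C11–C15 as its α,β bond and C13=C16 γ,δ to it (Claisen retron); the C8=C9 alkene holds both chains cis, so an oxygen bridge from C12 to C13 closes to a seven-membered allyl vinyl ether.
5. Stereochemistry: C1/C10 from a CBS desymmetrization, C5 by equilibration, C6 by hydride attack anti to the axial methyls; the temporary C13 carbinol comes from a catalytic asymmetric Sakurai reaction and is relayed to C11 ([3,3] shift), then to C13 and C12 (ene transition state).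

Key step: step 15

Remark: locants follow the ent-kaurane-derived skeleton (ring A = C1–C5, C10; ring B = C5–C10; ring C = C8, C9, C11–C14; ring D = C11, C12, C13, C16, C15; C17 = exocyclic methylene). The enantiomer named for each chiral catalyst is assumed to deliver the stated configuration; if the sense were opposite, the antipodal catalyst would be used.

Route

Step 1
Reactants: 1 2-methylcyclohexane-1,3-dione
Product: 2 2-ethynyl-2-methylcyclohexane-1,3-dione
Conditions: TMS-EBX, TBAF, THF, −78 °C to rt
Reagents that add atoms: 1-[(trimethylsilyl)ethynyl]-1,2-benziodoxol-3(1H)-one (TMS-EBX), C[Si](C)(C)C#CI1OC(=O)c2ccccc12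
Why: Electrophilic α-alkynylation of the stabilized dione enolate with an ethynylbenziodoxolone should create the quaternary C10 carrying the alkyne that becomes C9 and C11.

Step 2
Reactants: 2 2-ethynyl-2-methylcyclohexane-1,3-dione
Product: 3 (2R,3S)-2-ethynyl-3-hydroxy-2-methylcyclohexan-1-one (hydroxyl cis to methyl)
Conditions: (R)-2-methyl-CBS-oxazaborolidine (20 mol %), catecholborane, PhMe, −78 °C
Reagents that add atoms: none
Why: CBS desymmetrizing reduction of the prochiral 2,2-disubstituted 1,3-dione; the catalyst fixes the carbinol configuration and hydride should enter anti to the bulkier methyl (syn to the slim ethynyl), so the hydroxyl ends cis to methyl.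

Step 3
Reactants: 3 (2R,3S)-2-ethynyl-3-hydroxy-2-methylcyclohexan-1-one
Product: 4 (2R,3S)-3-[(tert-butyldimethylsilyl)oxy]-2-ethynyl-2-methylcyclohexan-1-one
Conditions: TBSOTf, 2,6-lutidine, CH2Cl2, 0 °C
Reagents that add atoms: tert-butyldimethylsilyl triflate, CC(C)(C)[Si](C)(C)OS(=O)(=O)C(F)(F)F
Why: Standard silylation of a hindered secondary alcohol; the ether should survive the basic and Lewis-acidic steps that follow.

Step 4
Reactants: 4 (2R,3S)-3-[(tert-butyldimethylsilyl)oxy]-2-ethynyl-2-methylcyclohexan-1-one
Product: 5 (2R,3S)-3-[(tert-butyldimethylsilyl)oxy]-2-ethynyl-2,6,6-trimethylcyclohexan-1-one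
Conditions: KOtBu, MeI (excess), t-BuOH/THF, 0 °C to rt
Reagents that add atoms: iodomethane, CI
Why: Exhaustive enolate methylation at the only enolizable position (C4) installs the gem-dimethyl group; C10 is quaternary, so the β-silyloxy group cannot be eliminated.

Step 5
Reactants: 5 (2R,3S)-3-[(tert-butyldimethylsilyl)oxy]-2-ethynyl-2,6,6-trimethylcyclohexan-1-one
Product: 6 (4R,5S)-5-[(tert-butyldimethylsilyl)oxy]-4-ethynyl-4,8,8-trimethyl-1-oxaspiro[2.5]octane (epimers at the spiro carbon)
Conditions: Me3S+ I−, n-BuLi, THF, −10 °C to rt
Reagents that add atoms: trimethylsulfonium iodide, C[S+](C)C.[I-]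
Why: Corey–Chaykovsky epoxidation; the small sulfur ylide should add to the non-enolizable, doubly neopentyl ketone, and the spiro configuration is lost in step 6.

Step 6
Reactants: 6 (4R,5S)-5-[(tert-butyldimethylsilyl)oxy]-4-ethynyl-4,8,8-trimethyl-1-oxaspiro[2.5]octane
Product: 7 (1R,2R,3S)-3-[(tert-butyldimethylsilyl)oxy]-2-ethynyl-2,6,6-trimethylcyclohexane-1-carbaldehyde
Conditions: BF3·OEt2 (cat.), CH2Cl2, −78 °C; then K2CO3, MeOH, rt
Reagents that add atoms: none
Why: Meinwald rearrangement (opening to the tertiary C5 cation, then 1,2-hydride shift) should give the aldehyde; base equilibration should place the formyl group equatorial and trans to the ethynyl group, so that C5–H is anti to the C10 methyl, and C5 stays adjustable α to a carbonyl group up to ketone 17.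

Step 7
Reactants: 8 methacrolein; 9 2-(chloromethyl)-3-(trimethylsilyl)prop-1-ene
Product: 11 (3R)-5-(chloromethyl)-2-methylhexa-1,5-dien-3-ol, via silyl ether 10 (not isolated)
Conditions: acyloxyborane from (2R,3R)-2-O-(2,6-diisopropoxybenzoyl)tartaric acid and BH3·THF (20 mol %), EtCN, −78 °C; then 1 M HCl
Reagents that add atoms: none
Why: Catalytic asymmetric Hosomi–Sakurai allylation; the tartrate-derived boron Lewis acid should shield one face of the bound enal and give the (R)-carbinol (future C13), while the chloromethyl group stays as the second allylic handle.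

Step 8
Reactants: 11 (3R)-5-(chloromethyl)-2-methylhexa-1,5-dien-3-ol
Product: 12 (3R)-5-(chloromethyl)-3-(ethenyloxy)-2-methylhexa-1,5-diene
Conditions: ethyl vinyl ether (solvent), Hg(OAc)2 (10 mol %), reflux
Reagents that add atoms: ethyl vinyl ether, C=COCC
Why: Mercury-catalysed transetherification, the standard preparation of allyl vinyl ethers; it masks the alcohol and supplies C12.

Step 9
Reactants: 12 (3R)-5-(chloromethyl)-3-(ethenyloxy)-2-methylhexa-1,5-diene; 7 (1R,2R,3S)-3-[(tert-butyldimethylsilyl)oxy]-2-ethynyl-2,6,6-trimethylcyclohexane-1-carbaldehyde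
Product: 14 C6 carbinol (both C6 epimers) carrying the C7–C8(=CH2)–C14–C13(O-vinyl)–isopropenyl chain on C5 of ring A, via allylzinc chloride 13 (not isolated)
Conditions: Zn, LiCl, THF, rt; then 7, −78 to 0 °C
Reagents that add atoms: none
Why: Zinc insertion into the allylic chloride and carbonyl allylation of the hindered aldehyde; the 2-substituted allyl unit is symmetric, so there is no regiochemical issue, and the C6 epimers converge in step 10.

Step 10
Reactants: 14 C6 carbinol
Product: 15 C6 ketone (β,γ-unsaturated; ring B still open)
Conditions: Dess–Martin periodinane, NaHCO3, CH2Cl2, 0 °C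
Reagents that add atoms: none
Why: Buffered Dess–Martin oxidation removes the uncontrolled C6 stereocenter and should spare the vinyl ether and the skipped enone.

Step 11
Reactants: 15 C6 ketone
Product: 17 tricyclic 6-oxo dienol ether (oxepine O–C12=C11–C9=C8–C14–C13 fused to ring B; 13R isopropenyl; C1 OTBS), via C9-vinyl triene 16 (not isolated)
Conditions: second-generation Grubbs catalyst (H2IMes)(PCy3)Cl2Ru=CHPh (10 mol %), 1,4-benzoquinone (10 mol %), ethylene (1 atm), PhMe, 60 °C; then argon, 90 °C
Reagents that add atoms: none
Why: Ring-closing enyne metathesis of the C9≡C11 alkyne with the 1,1-disubstituted C8 alkene should close ring B as the tetrasubstituted C8=C9 diene; enol-ether ring-closing metathesis of the new vinyl group with the O-vinyl group should then close the oxepine, and C5 keeps the trans-fused arrangement, which is also the thermodynamic one α to the ketone.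

Step 12
Reactants: 17 tricyclic 6-oxo dienol ether
Product: 18 axial C6 alcohol (hydroxyl cis to the C10 methyl)
Conditions: NaBH4, MeOH/CH2Cl2, −20 °C
Reagents that add atoms: none
Why: Hydride should attack the C6 ketone from the face anti to the axial C10 and C4 methyl groups, giving the axial alcohol.

Step 13
Reactants: 18 axial C6 alcohol
Product: 19 C1,C6-diol
Conditions: TBAF, THF, 50 °C
Reagents that add atoms: none
Why: Fluoride desilylation under basic conditions, which should leave the acid-sensitive dienol ether intact.

Step 14
Reactants: 19 C1,C6-diol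
Product: 20 C1,C6-diacetate (key-step substrate)
Conditions: Ac2O, DMAP, pyridine, 50 °C
Reagents that add atoms: acetic anhydride, CC(=O)OC(C)=O
Why: DMAP-catalysed acetylation of both secondary alcohols, done before the C12 hydroxyl exists so that it stays free in the target.

Step 15
Reactants: 20 C1,C6-diacetate
Product: 22 tetracyclic 12-hydroxy-8,16(17)-diene (15-deoxo target), via cycloheptadiene carbaldehyde 21 (not isolated)
Conditions: degassed PhMe, BHT, NaHCO3 (solid), 180 °C, sealed tube
Reagents that add atoms: none
Why: Heating should trigger a Claisen rearrangement of the cyclic allyl vinyl ether C11=C12–O–C13–C16=C15 through a boat-like [3,3] transition state, forming C11–C15 and unveiling the C12 aldehyde in 21, which should then undergo a transannular carbonyl-ene reaction that forms C12–C13 and moves a C17 hydrogen to oxygen. The closest known reaction types are the thermal rearrangement of 2-alkenyl cyclic enol ethers to cycloalkene carbaldehydes, tandem Claisen–ene sequences and the citronellal-to-isopulegol ene cyclization. The [3,3] shift transposes the seven-membered oxepine into the seven-membered carbocycle C9–C11–C15–C16–C13–C14–C8, and the ene step then closes the six-membered ring C (C8, C9, C11, C12, C13, C14) and the five-membered ring D (C11, C12, C13, C16, C15) with one bond across that carbocycle, leaving the exocyclic C16=C17. C11 is set by suprafacial chirality transfer from the (R)-carbinol C13, whose isopropenyl group lies on the face anti to the C10 methyl and can reach C11 only there; C13 is then fixed because the one-carbon bridge can span C11 and C13 only on the face that carries the formyl group; C12 is set by the cyclic ene transition state, in which the carbonyl oxygen must point toward the hydrogen donor C17 and so ends syn to the C15–C16 bridge. The step needs the [3,3] shift to outrun 1,5-hydrogen shifts of the dienol ether and needs hydrogen transfer from C17 and not from C15; the first is helped by the alkyl groups on C13 and C16 and by the reversibility of the first hydrogen shift, the second because the C15 hydrogens, tied to C11, are poorly aligned with the alkene π system and the carbonyl oxygen.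

Step 16
Reactants: 22 tetracyclic 12-hydroxy-8,16(17)-diene
Product: 23 12,15-diol (allylic C15 alcohol; C15 configuration immaterial)
Conditions: SeO2 (0.5 equiv), t-BuOOH, CH2Cl2, rt
Reagents that add atoms: tert-butyl hydroperoxide, CC(C)(C)OO
Why: Riley allylic oxidation (ene reaction, then [2,3] shift) at the exocyclic methylene; only C15 can give up the allylic hydrogen because C13 is a bridgehead, and the shielded tetrasubstituted C8=C9 should react more slowly.

Step 17
Reactants: 23 12,15-diol
Product: 24 1alpha,6alpha-diacetoxyjungermannenone C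
Conditions: MnO2, CH2Cl2, rt
Reagents that add atoms: none
Why: Manganese dioxide oxidizes the allylic C15 alcohol to the α-methylene ketone and should leave the saturated, hindered C12 alcohol untouched.

Compound list

1 | 2-methylcyclohexane-1,3-dione | CC1C(=O)CCCC1=O | starting material
2 | 2-ethynyl-2-methylcyclohexane-1,3-dione | CC1(C#C)C(=O)CCCC1=O | intermediate
3 | (2R,3S)-2-ethynyl-3-hydroxy-2-methylcyclohexan-1-one | O=C1CCC[C@H](O)[C@@]1(C)C#C | intermediate
4 | (2R,3S)-3-[(tert-butyldimethylsilyl)oxy]-2-ethynyl-2-methylcyclohexan-1-one | O=C1CCC[C@H](O[Si](C)(C)C(C)(C)C)[C@@]1(C)C#C | intermediate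
5 | (2R,3S)-3-[(tert-butyldimethylsilyl)oxy]-2-ethynyl-2,6,6-trimethylcyclohexan-1-one | O=C1C(C)(C)CC[C@H](O[Si](C)(C)C(C)(C)C)[C@@]1(C)C#C | intermediate
6 | (4R,5S)-5-[(tert-butyldimethylsilyl)oxy]-4-ethynyl-4,8,8-trimethyl-1-oxaspiro[2.5]octane (spiro carbon unassigned) | C1OC12C(C)(C)CC[C@H](O[Si](C)(C)C(C)(C)C)[C@@]2(C)C#C | intermediate
7 | (1R,2R,3S)-3-[(tert-butyldimethylsilyl)oxy]-2-ethynyl-2,6,6-trimethylcyclohexane-1-carbaldehyde | O=C[C@@H]1C(C)(C)CC[C@H](O[Si](C)(C)C(C)(C)C)[C@@]1(C)C#C | intermediate
8 | methacrolein | CC(=C)C=O | starting material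
9 | 2-(chloromethyl)-3-(trimethylsilyl)prop-1-ene | C=C(CCl)C[Si](C)(C)C | starting material
10 | trimethylsilyl ether of 11 (formed in the flask) | C=C(C)[C@H](O[Si](C)(C)C)CC(=C)CCl | intermediate
11 | (3R)-5-(chloromethyl)-2-methylhexa-1,5-dien-3-ol | C=C(C)[C@H](O)CC(=C)CCl | intermediate
12 | (3R)-5-(chloromethyl)-3-(ethenyloxy)-2-methylhexa-1,5-diene | C=C(C)[C@H](OC=C)CC(=C)CCl | intermediate
13 | allylzinc chloride derived from 12 (formed in the flask) | C=C(C)[C@H](OC=C)CC(=C)C[Zn]Cl | intermediate
14 | C6 carbinol from union of 7 and 12 (C6 epimers) | C=C(C)[C@H](OC=C)CC(=C)CC(O)[C@@H]1C(C)(C)CC[C@H](O[Si](C)(C)C(C)(C)C)[C@@]1(C)C#C | intermediate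
15 | C6 ketone | C=C(C)[C@H](OC=C)CC(=C)CC(=O)[C@@H]1C(C)(C)CC[C@H](O[Si](C)(C)C(C)(C)C)[C@@]1(C)C#C | intermediate
16 | ring-B triene (C8=C9, C9-vinyl) carrying the pendant O-vinyl group (formed in the flask) | C=CC1=C(C[C@@H](OC=C)C(C)=C)CC(=O)[C@@H]2C(C)(C)CC[C@H](O[Si](C)(C)C(C)(C)C)[C@@]12C | intermediate
17 | tricyclic 6-oxo dienol ether (oxepine fused at C8=C9, 13R-isopropenyl, C1 OTBS) | C=C(C)[C@@H]1OC=CC2=C(C1)CC(=O)[C@@H]3C(C)(C)CC[C@H](O[Si](C)(C)C(C)(C)C)[C@@]23C | intermediate
18 | axial C6 alcohol of 17 | C=C(C)[C@@H]1OC=CC2=C(C1)C[C@H](O)[C@@H]3C(C)(C)CC[C@H](O[Si](C)(C)C(C)(C)C)[C@@]23C | intermediate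
19 | C1,C6-diol | C=C(C)[C@@H]1OC=CC2=C(C1)C[C@H](O)[C@@H]3C(C)(C)CC[C@H](O)[C@@]23C | intermediate
20 | C1,C6-diacetate (cyclic allyl vinyl ether) | C=C(C)[C@@H]1OC=CC2=C(C1)C[C@H](OC(C)=O)[C@@H]3C(C)(C)CC[C@H](OC(C)=O)[C@@]23C | intermediate
21 | cycloheptadiene carbaldehyde (C11–C15 formed, C12 aldehyde; formed in the flask) | O=C[C@H]1C2=C(C[C@H](OC(C)=O)[C@@H]3C(C)(C)CC[C@H](OC(C)=O)[C@@]23C)CC=C(C)C1 | intermediate
22 | 15-deoxo tetracycle (12-hydroxy, C16=C17, C8=C9) | C=C1C[C@@H]2C3=C(C[C@H](OC(C)=O)[C@@H]4C(C)(C)CC[C@H](OC(C)=O)[C@@]34C)C[C@H]1[C@@H]2O | intermediate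
23 | 12,15-diol (C15 unassigned) | C=C1C(O)[C@@H]2C3=C(C[C@H](OC(C)=O)[C@@H]4C(C)(C)CC[C@H](OC(C)=O)[C@@]34C)C[C@H]1[C@@H]2O | intermediate
24 | 1alpha,6alpha-diacetoxyjungermannenone C | C=C1C(=O)[C@@H]2C3=C(C[C@H](OC(C)=O)[C@@H]4C(C)(C)CC[C@H](OC(C)=O)[C@@]34C)C[C@H]1[C@@H]2O | target

Total step count: 17. Longest linear sequence: 15 steps (steps 1–6, then 9–17).

The three steps most likely to fail:

First risk, step 15. Sigmatropic 1,5-hydrogen shifts of the cyclic dienol ether may compete with the [3,3] shift; that would erase the C13 stereocenter and drain material into a conjugated trienol ether. The fallback for step 15 gives up the thermal pericyclic cascade for a stepwise, Lewis-acid-mediated sequence at low temperature, where hydrogen shifts are frozen. It sets out from 20: methylaluminium bis(4-bromo-2,6-di-tert-butylphenoxide) in CH2Cl2 at −78 °C should effect a charge-accelerated Claisen rearrangement to aldehyde 21, now isolated. Me2AlCl in CH2Cl2 at −78 to 0 °C should then promote the carbonyl-ene closure, and the fallback comes back to the route at 22. It makes no new compound, hence the entry F0.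

Second risk, step 11. The vinyl ether may sequester the ruthenium catalyst as an unreactive alkoxycarbene before the enyne closure, the tetrasubstituted C8=C9 may close slowly, and the new vinyl group may close onto the isopropenyl group instead. The fallback for step 11 forms ring B on a substrate without the vinyl ether and attaches it only afterwards. It sets out from 11: silylation (Et3SiCl, imidazole, CH2Cl2) should give (3R)-5-(chloromethyl)-2-methyl-3-(triethylsilyloxy)hexa-1,5-diene F1. Zinc insertion (Zn, LiCl, THF) should turn it into the triethylsilyloxy allylzinc chloride F2, which should add to 7 to give the 13-triethylsilyloxy C6 carbinol F3. Dess–Martin oxidation should give the 13-triethylsilyloxy C6 ketone F4. Enyne ring-closing metathesis under ethylene with the second-generation Grubbs catalyst (H2IMes)(PCy3)Cl2Ru=CHPh should give the 13-triethylsilyloxy ring-B triene F5. Selective removal of the triethylsilyl group (PPTS, MeOH, 0 °C) should give the 13-hydroxy ring-B triene F6. Vinyl transfer from ethyl vinyl ether with Hg(OAc)2 should then give 16, now isolated, and a separate enol-ether ring-closing metathesis should come back to the route at 17.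

Third risk, step 2. Hydride may be delivered to the wrong enantiotopic carbonyl or to the wrong face, which would give the hydroxyl trans to methyl or low enantiomeric purity. The fallback for step 2 replaces the oxazaborolidine by a biocatalytic desymmetrization. It sets out from 2: a ketoreductase (alcohol dehydrogenase class), chosen from a panel for the cis-hydroxy product and run with NADPH recycling by glucose and glucose dehydrogenase in buffer, should reduce one carbonyl under enzyme control and come back to the route at 3. It makes no new compound, hence the entry F0.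

Further compounds
F0 | step 15 | none | none
F1 | step 11 | (3R)-5-(chloromethyl)-2-methyl-3-(triethylsilyloxy)hexa-1,5-diene | C=C(C)[C@H](O[Si](CC)(CC)CC)CC(=C)CCl
F2 | step 11 | triethylsilyloxy allylzinc chloride | C=C(C)[C@H](O[Si](CC)(CC)CC)CC(=C)C[Zn]Cl
F3 | step 11 | 13-triethylsilyloxy C6 carbinol | C=C(C)[C@H](O[Si](CC)(CC)CC)CC(=C)CC(O)[C@@H]1C(C)(C)CC[C@H](O[Si](C)(C)C(C)(C)C)[C@@]1(C)C#C
F4 | step 11 | 13-triethylsilyloxy C6 ketone | C=C(C)[C@H](O[Si](CC)(CC)CC)CC(=C)CC(=O)[C@@H]1C(C)(C)CC[C@H](O[Si](C)(C)C(C)(C)C)[C@@]1(C)C#C
F5 | step 11 | 13-triethylsilyloxy ring-B triene | C=CC1=C(C[C@@H](O[Si](CC)(CC)CC)C(C)=C)CC(=O)[C@@H]2C(C)(C)CC[C@H](O[Si](C)(C)C(C)(C)C)[C@@]12C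
F6 | step 11 | 13-hydroxy ring-B triene | C=CC1=C(C[C@@H](O)C(C)=C)CC(=O)[C@@H]2C(C)(C)CC[C@H](O[Si](C)(C)C(C)(C)C)[C@@]12C
F0 | step 2 | none | none
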